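The plan rests on disconnecting C3–C3a (furo[3,4-c]furan numbering: ring A = C1(aryl)–O2–C3H2–C3a(OH)–C6a; ring B = C3a–C4(aryl)–O5–C6H2–C6a). Because C3a lies β to O5 across C4, ring B is built as a 5-aryl-2,3-dihydrofuran whose nucleophilic enol-ether carbon is C3a, while C3 is a formaldehyde unit parked on O2 as a MOM ether. Silyl triflate ionises that acetal and the oxocarbenium ion closes ring A on C3a in one Prins-type operation, giving the bicyclic enol ether; syn-hydroboration then installs the C3a hydroxyl and the endo C4 aryl. The precursor is a monocyclic dihydrofuran carrying the C1 side chain from an Evans syn-aldol.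

Key step: step 6

Remark: compounds 1, 2, 5 and 10 (as a THF solution) are taken as commercial; "aryl" is 3,4-dimethoxyphenyl throughout, and the locants above are used for all bicyclic compounds.

Step 1
Reactants: 1 3-cyanopropanoic acid; 2 (S)-4-benzyloxazolidin-2-one
Product: 4 (S)-4-benzyl-3-(3-cyanopropanoyl)oxazolidin-2-one, via mixed pivalic anhydride 3 (not isolated)
Conditions: PivCl, Et3N, THF, −20 °C; then LiCl, 2, −20 °C → rt
Reagents that add atoms: none
Why: N-acylation of the oxazolidinone through the mixed pivalic anhydride (LiCl-assisted acyl transfer) is the standard way to load the Evans auxiliary, the nitrile is inert to it and no stereocentre is formed.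

Step 2
Reactants: 4; 5 3,4-dimethoxybenzaldehyde
Product: 7 (S)-4-benzyl-3-[(2S,3S)-2-(cyanomethyl)-3-(3,4-dimethoxyphenyl)-3-hydroxypropanoyl]oxazolidin-2-one, via boron enolate 6 (not isolated)
Conditions: Bu2BOTf, i-Pr2NEt, CH2Cl2, 0 °C; 5, −78 → 0 °C; pH 7 buffer, MeOH, 30% H2O2, 0 °C
Reagents that add atoms: none
Why: Evans syn-aldol, in which the Z boron enolate 6 adds to the aldehyde through a closed Zimmerman–Traxler chair on the face opposite the benzyl group of the (S)-auxiliary, which should set the future C6a and C1 together as the 2S,3S syn pair while the nitrile is not enolised.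

Step 3
Reactants: 7
Product: 8 (S)-4-benzyl-3-[(2S,3S)-2-(cyanomethyl)-3-(3,4-dimethoxyphenyl)-3-(methoxymethoxy)propanoyl]oxazolidin-2-one
Conditions: MOMCl, i-Pr2NEt, Bu4NI (cat.), CH2Cl2, 0 °C → rt
Reagents that add atoms: chloromethyl methyl ether, COCCl
Why: Standard MOM protection (O-alkylation with an α-chloro ether) masks the C1 hydroxyl and at the same time places the future C3 carbon on O2, without touching either stereocentre.

Step 4
Reactants: 8
Product: 9 (3R,4S)-4-(3,4-dimethoxyphenyl)-3-(hydroxymethyl)-4-(methoxymethoxy)butanenitrile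
Conditions: LiBH4, MeOH (1 equiv), THF, 0 °C
Reagents that add atoms: none
Why: Reductive removal of the Evans auxiliary with LiBH4 should reduce only the exocyclic imide carbonyl to the primary alcohol (future O5–C6), leaving the nitrile, the MOM ether and both stereocentres untouched (the descriptor at C3 changes only by priority).

Step 5
Reactants: 9; 10 3,4-dimethoxyphenylmagnesium bromide
Product: 12 (3R)-5-(3,4-dimethoxyphenyl)-3-[(S)-(3,4-dimethoxyphenyl)(methoxymethoxy)methyl]-2,3-dihydrofuran, via hydroxy ketone 11 (not isolated)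
Conditions: 10 (3.5 equiv), CuBr·SMe2 (5 mol %), THF, 0 → 60 °C; aq. citric acid, rt; then PPTS (cat.), 4 Å MS, CH2Cl2, rt
Reagents that add atoms: none
Why: Copper-catalysed Grignard addition to the nitrile (the first equivalent is consumed by the hydroxyl) gives a ketimine whose mild acid hydrolysis frees the γ-hydroxy aryl ketone 11, and acid-catalysed hemiketalisation and dehydration then close ring B as the cyclic enol ether, with C1 and C6a untouched.

Step 6
Reactants: 12
Product: 14 (1S,6aR)-1,4-bis(3,4-dimethoxyphenyl)-6,6a-dihydro-1H,3H-furo[3,4-c]furan, via bicyclic oxocarbenium triflate 13 (not isolated)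
Conditions: Me3SiOTf (1.3 equiv), 2,6-di-tert-butyl-4-methylpyridine (2 equiv), CH2Cl2 (0.01 M), −78 → −30 °C; Et3N quench
Reagents that add atoms: none
Why: Me3SiOTf silylates the terminal methoxy oxygen of the MOM ether and expels MeOSiMe3, leaving the alkoxymethyl oxocarbenium ion O2=C3H2; C3a, the nucleophilic β-carbon of the cyclic enol ether, attacks C3 to form the C3–C3a bond, and the resulting 2-aryl oxocarbenium ion 13 (charge on C4/O5, stabilised by the dimethoxyphenyl group) loses H-3a to the hindered pyridine to give the tetrasubstituted enol ether 14. The closest known reaction type is the Lewis acid-mediated intramolecular Prins-type (Mukaiyama-like) cyclisation of acetal-derived oxocarbenium ions onto 2,3-dihydrofurans and other enol ethers, with MOM ethers as established alkoxymethyl cation sources. Ring A (C1, O2, C3, C3a, C6a) closes in a 5-exo-trig mode with respect to the C3a=C4 enol ether (C4 stays outside the new ring) and endo with respect to the O2=C3 oxocarbenium unit. No new stereocentre survives the step (C3a becomes trigonal), but the ring fusion in 13 is necessarily cis because the three-atom tether on C6a can reach only the face of C3a on which it stands, and C1 and C6a are carried over unchanged (C1 already has the thermodynamically preferred exo aryl). The step needs (a) ionisation of the O–CH2–OMe bond rather than the benzylic C1–O2 bond and (b) C-alkylation by the enol ether rather than attack of the dimethoxyphenyl ring or protonation of the enol ether: (a) should be secured by silylation of the less hindered methoxy oxygen at low temperature, (b) by the far higher nucleophilicity of the enol ether, its five-membered transition state, high dilution and the proton-free buffered medium. Regiochemistry at the nucleophile is unambiguous, since C4 is the α-carbon of the enol ether and only C3a carries π-nucleophilic character.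

Step 7
Reactants: 14
Product: 16 (1S,3aS,4S,6aR)-1,4-bis(3,4-dimethoxyphenyl)tetrahydro-1H,3H-furo[3,4-c]furan-3a(4H)-ol (target CNP0422369.6), via alkylborane 15 (not isolated)
Conditions: BH3·THF, THF, 0 °C; then NaOH, 30% H2O2, 0 °C → rt
Reagents that add atoms: hydrogen peroxide, OO
Why: Hydroboration–oxidation of an enol ether, in which boron adds to the β-carbon C3a and hydrogen to C4 syn from the convex face (the face of H-6a, the only one leading to the cis-fused skeleton), and oxidation with retention should give the C3a–OH and C4–H on that face, i.e. the C4 aryl endo and trans to the hydroxyl.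

Compound list
1 | 3-cyanopropanoic acid | N#CCCC(=O)O | starting material
2 | (S)-4-benzyloxazolidin-2-one | O=C1N[C@@H](Cc2ccccc2)CO1 | starting material
3 | 3-cyanopropanoic pivalic anhydride | CC(C)(C)C(=O)OC(=O)CCC#N | intermediate
4 | (S)-4-benzyl-3-(3-cyanopropanoyl)oxazolidin-2-one | N#CCCC(=O)N1[C@@H](Cc2ccccc2)COC1=O | intermediate
5 | 3,4-dimethoxybenzaldehyde | COc1ccc(C=O)cc1OC | starting material
6 | Z dibutylboron enolate of 4 | N#CC/C=C(\OB(CCCC)CCCC)N1[C@@H](Cc2ccccc2)COC1=O | intermediate
7 | (S)-4-benzyl-3-[(2S,3S)-2-(cyanomethyl)-3-(3,4-dimethoxyphenyl)-3-hydroxypropanoyl]oxazolidin-2-one | COc1ccc([C@@H](O)[C@H](CC#N)C(=O)N2[C@@H](Cc3ccccc3)COC2=O)cc1OC | intermediate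
8 | (S)-4-benzyl-3-[(2S,3S)-2-(cyanomethyl)-3-(3,4-dimethoxyphenyl)-3-(methoxymethoxy)propanoyl]oxazolidin-2-one | COCO[C@H](c1ccc(OC)c(OC)c1)[C@H](CC#N)C(=O)N1[C@@H](Cc2ccccc2)COC1=O | intermediate
9 | (3R,4S)-4-(3,4-dimethoxyphenyl)-3-(hydroxymethyl)-4-(methoxymethoxy)butanenitrile | COCO[C@H](c1ccc(OC)c(OC)c1)[C@H](CC#N)CO | intermediate
10 | 3,4-dimethoxyphenylmagnesium bromide | COc1ccc([Mg]Br)cc1OC | starting material
11 | (3R,4S)-1,4-bis(3,4-dimethoxyphenyl)-3-(hydroxymethyl)-4-(methoxymethoxy)butan-1-one | COCO[C@H](c1ccc(OC)c(OC)c1)[C@@H](CO)CC(=O)c1ccc(OC)c(OC)c1 | intermediate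
12 | (3R)-5-(3,4-dimethoxyphenyl)-3-[(S)-(3,4-dimethoxyphenyl)(methoxymethoxy)methyl]-2,3-dihydrofuran | COCO[C@H](c1ccc(OC)c(OC)c1)[C@H]1COC(c2ccc(OC)c(OC)c2)=C1 | intermediate
13 | (1S,3aR,6aR)-1,4-bis(3,4-dimethoxyphenyl)-3,3a,6,6a-tetrahydro-1H-furo[3,4-c]furan-5-ium trifluoromethanesulfonate (cis-fused, H-3a and H-6a cis) | COc1ccc([C@H]2OC[C@H]3[C@@H]2C[O+]=C3c2ccc(OC)c(OC)c2)cc1OC.[O-]S(=O)(=O)C(F)(F)F | intermediate
14 | (1S,6aR)-1,4-bis(3,4-dimethoxyphenyl)-6,6a-dihydro-1H,3H-furo[3,4-c]furan | COc1ccc([C@H]2OCC3=C(c4ccc(OC)c(OC)c4)OC[C@H]23)cc1OC | intermediate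
15 | C3a-borane adduct of 14 (BH2 on C3a and H on C4 both cis to H-6a) | COc1ccc([C@H]2OC[C@@]3(B)[C@@H]2CO[C@H]3c2ccc(OC)c(OC)c2)cc1OC | intermediate
16 | (1S,3aS,4S,6aR)-1,4-bis(3,4-dimethoxyphenyl)tetrahydro-1H,3H-furo[3,4-c]furan-3a(4H)-ol | COc1ccc([C@H]2OC[C@@]3(O)[C@@H]2CO[C@H]3c2ccc(OC)c(OC)c2)cc1OC | target

Total step count: 7. Longest linear sequence: 7 steps (from 1).

Steps most likely to fail

1. Step 6 (key step). What may go wrong: ionisation of the benzylic C1–O2 bond instead of the acetal C–OMe bond, or protonation and oligomerisation of the electron-rich cyclic enol ether before it captures the oxocarbenium ion. Fallback (order of the two ring closures reversed): set out from hydroxy ketone 11, isolated after the citric acid work-up of step 5 without the PPTS treatment. Silylation with t-BuMe2SiOTf/Et3N (CH2Cl2, −78 → 0 °C) should give the Z silyl enol ether with the primary hydroxyl silylated, bis-silyl compound F1. Catalytic Me3SiOTf (CH2Cl2, −78 °C) should then trigger a Mukaiyama-type cyclisation of this acyclic silyl enol ether onto the MOM-derived oxocarbenium ion, closing ring A through the same C3–C3a bond to the 4-aroyl tetrahydrofuran F2 (epimers at C3a, which equilibrate through the enol). HF·pyridine (THF, 0 °C → rt) should remove the silyl ether and, by hemiketalisation of the cis epimer with the C6 hydroxyl and dehydration, return to the route at 14.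

2. Step 5. What may go wrong: addition of the magnesium alkoxide to the nitrile (iminolactone formation) or α-deprotonation of the nitrile outpacing aryl transfer, so that no ketimine forms. Fallback (a lactone instead of the nitrile as acceptor): from 9, NaOH in aqueous EtOH at reflux should hydrolyse the nitrile to the sodium hydroxy carboxylate F3, which on acidification to pH 4 (aq. HCl, 0 °C) should lactonise to the γ-butyrolactone F4. 3,4-Dimethoxyphenyllithium F5 (from 4-bromo-1,2-dimethoxybenzene and n-BuLi, THF, −78 °C; 1.1 equiv) should add once at −78 °C to give 11 as its lactol; the route is rejoined at 11, which is dehydrated to 12 with PPTS as in step 5.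

3. Step 7. What may go wrong: slow hydroboration of the tetrasubstituted enol ether, β-elimination of the β-alkoxy organoborane, or erosion of facial selectivity. Fallback (epoxidation–reduction in place of hydroboration): from 14, dimethyldioxirane (acetone/CH2Cl2, −78 → 0 °C) should epoxidise the enol ether from the convex face to the 3a,4-epoxide F6. i-Bu2AlH (CH2Cl2, −78 °C) should then open the ketal-type C4–O bond and deliver hydride to C4 on the face of the departing oxygen, giving 16 directly.

Further compounds
F1 | step 6 | bis-silyl derivative of 11 (Z tert-butyldimethylsilyl enol ether of the aryl ketone, primary tert-butyldimethylsilyl ether) | COCO[C@H](c1ccc(OC)c(OC)c1)[C@@H](CO[Si](C)(C)C(C)(C)C)/C=C(\O[Si](C)(C)C(C)(C)C)c1ccc(OC)c(OC)c1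
F2 | step 6 | [(4R,5S)-4-{[(tert-butyldimethylsilyl)oxy]methyl}-5-(3,4-dimethoxyphenyl)tetrahydrofuran-3-yl](3,4-dimethoxyphenyl)methanone, both epimers at the aroyl-bearing carbon | COc1ccc([C@H]2OCC(C(=O)c3ccc(OC)c(OC)c3)[C@@H]2CO[Si](C)(C)C(C)(C)C)cc1OC
F3 | step 5 | sodium (3R,4S)-4-(3,4-dimethoxyphenyl)-3-(hydroxymethyl)-4-(methoxymethoxy)butanoate | COCO[C@H](c1ccc(OC)c(OC)c1)[C@H](CC(=O)[O-])CO.[Na+]
F4 | step 5 | (R)-4-[(S)-(3,4-dimethoxyphenyl)(methoxymethoxy)methyl]dihydrofuran-2(3H)-one | COCO[C@H](c1ccc(OC)c(OC)c1)[C@H]1COC(=O)C1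
F5 | step 5 | 3,4-dimethoxyphenyllithium | [Li]c1ccc(OC)c(OC)c1
F6 | step 7 | 3a,4-epoxide of 14 on the convex face (oxirane oxygen cis to H-6a) | COc1ccc([C@H]2OC[C@@]3(O4)[C@@H]2CO[C@@]34c2ccc(OC)c(OC)c2)cc1OC
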